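Start from what cannot drift: each Pdt takes one Sbt and one Ptn, and the grey, teal and violet flasks are charged with the two in equal amounts, so in them cSbt = cPtn = charge − cPdt throughout, bound and free counted together.

| flask | Sbt | Ptn | Ctl | time |
|---|---|---|---|---|
| grey | 0.0500 M | 0.0500 M | 0.00500 M |  |
| green | 0.0300 M | 0.0300 M | 0.00500 M |  |
| teal | 0.0500 M | 0.0500 M | 0.0100 M |  |
| violet | 0.0500 M | 0.0500 M | 0.00500 M | 63 min |

- grey run (time / min: [Pdt] / M): 0.84: 0.0036; 1.6: 0.0067; 3.0: 0.0115; 5.8: 0.0189; 11: 0.0260; 21: 0.0328
- green run (time / min: [Pdt] / M): 0.84: 0.0019; 1.6: 0.0036; 3.0: 0.0062; 5.8: 0.0093; 11: 0.0133; 21: 0.0168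
- teal run (time / min: [Pdt] / M): 0.84: 0.0069; 1.6: 0.0114; 3.0: 0.0186; 5.8: 0.0266; 11: 0.0330; 21: 0.0375

(readings scatter by 3 × 10⁻⁴ M)

* the power of [Ctl] that the first rate follows, about the charge of the grey run; measure it at two percent of Sbt made into Pdt
* the green run starts with 0.0200 M less of Sbt and of Ptn than the grey run, and with no Pdt. Compared where both hold the same amount of Sbt, once fifteen percent of what the green run was charged with has turned into Pdt, is the green run faster, slower or alike (within a tenth)?
* Pdt in the violet run at 63 min, as a share of the Sbt charged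

- Overall: Sbt + Ptn -> Pdt, with Ctl as catalyst.
- Constant volume, constant temperature.
- Bound and free are read together.
- An order is taken over about fifteen percent of the charge, up and down.

Now treat the violet flask as the grey flask read later, and look for a clock that lets teal speak for it. Take cCtl·t. Teal at 11 min holds 0.0330 M and grey at 21 min holds 0.0328 M, on clocks of 6.60 M·s and 6.30 M·s, so the readings nearly overlay.

Plot 1/cSbt against this clock and freeze its slope. Between its last two readings teal gives the late clock slope, the change of 1/cSbt per unit of cCtl·t, 212 M⁻² min⁻¹, a reading with its scatter. Grey over its last two readings gives 329 M⁻² min⁻¹, on a clock window that teal's doubles. The slope is falling.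

Build the bracket. Floor first: violet's clock ends at 18.9 M·s, later than teal's last 12.6 M·s, so violet stands above teal's 75.0%. For a ceiling, carry teal on at the frozen slope: 80.4%. Raise the floor by letting the slope fall once more by the same ratio, to 136 M⁻² min⁻¹. That is my own assumption, and a generous one, since the remaining stretch is shorter than a doubling. It gives 78.8%. My bracket is 1.6 percentage points wide.

The forecast says 0.95 for the catalyst power, faster for the green flask, and 79.5% for violet: “Extrapolating to 63 min gives about 0.040 M, or about 79–80%, with a possible plateau.” That value lies inside the bracket, reached by the same overlay and a tail extrapolated from teal's last reading.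

The flask gives 0.95, faster and 79.2%, inside the bracket.

    Ctl + Sbt ⇌ Ctl.Sbt, settled at all times (37.50 M⁻¹)
    Ctl.Sbt + Ptn → Pdt + Ctl + Lvg (51.96 M⁻¹ min⁻¹)
    2 Ctl → 2 Q (66.60 M⁻¹ min⁻¹)
    Ctl + Ptn ⇌ Ctl.Ptn, settled at all times (39.20 M⁻¹)

Grey reaches half its charge at 9.58 min and teal at 5.19 min, a ratio of 1.85. Put the clock slope to use again: from teal's last reading to violet's end it averages 156 M⁻² min⁻¹, below 212 M⁻² min⁻¹ and above 136 M⁻² min⁻¹. The green flask, reaching half its charge at 15.3 min, averages 435 M⁻² min⁻¹ from its start, twice the late slope of teal.

The data are calculated on assumed constants.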